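The ten-membered ring is closed at the C8–C9 bond by an intramolecular allylboration. An aldehyde at C8, carried by a preformed trans-γ-lactone, is attacked by the CH2 terminus (C9) of an α-substituted 2-methylallyl pinacol boronate whose boron sits on C1 next to the silylated C2 carbinol. The step exploits the (Z)-C1=C10 alkene that lies between the C2 and C8 carbinols in the ten-membered ring: one chair transition state should deliver the ring, the Z alkene and the C8 stereocentre by chirality transfer from C1. The precursor, a boronate alcohol oxidized in the flask, comes from a vinylogous aldol, an Evans aldol–lactonization and a copper-catalysed allylic borylation.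

Key step: step 10

Remark on numbering: germacrane numbering is used throughout. C1–C10 are the ring carbons (C2 carbinol, C6 lactone oxygen, C8 ester), C11/C12/C13 are the lactone α-carbon, carbonyl and exocyclic methylene, and C14/C15 are the methyls on C10/C4.

Step 1
Reactants: 1 3-methylbut-2-enal
Product: 2 (E)-tert-butyl(dimethyl)[(3-methylbuta-1,3-dien-1-yl)oxy]silane
Conditions: TBSOTf, Et3N, Et2O, 0 °C to rt
Reagents that add atoms: tert-butyldimethylsilyl triflate CC(C)(C)[Si](C)(C)OS(=O)(=O)C(F)(F)F
Why: Silyl dienol ether formation: O-silylation of the enal and γ-deprotonation by Et3N should give the (E)-1-silyloxy-1,3-diene that serves as vinylogous nucleophile.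

Step 2
Reactants: 2 silyl dienol ether; 1 3-methylbut-2-enal
Product: 3 (2E,5R)-5-hydroxy-3,7-dimethylocta-2,6-dienal
Conditions: N-tosyl-L-tryptophan-derived B-phenyl oxazaborolidinone (0.5 equiv), i-PrOH, EtCN, −78 °C
Reagents that add atoms: none
Why: Enantioselective vinylogous Mukaiyama aldol reaction: the chiral boron Lewis acid binds the enal and blocks one face, so γ-attack of 2 should set C2 as R (the D-tryptophan-derived catalyst is taken if the sense proves opposite) and give the conjugated (E)-enal.

Step 3
Reactants: 3 hydroxy enal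
Product: 4 (2E,5R)-5-[(tert-butyldimethylsilyl)oxy]-3,7-dimethylocta-2,6-dienal
Conditions: TBSCl, imidazole, DMF, rt
Reagents that add atoms: tert-butyldimethylsilyl chloride CC(C)(C)[Si](C)(C)Cl
Why: Silyl ether protection of the secondary allylic alcohol under mild imidazole catalysis, which should not trigger vinylogous β-elimination.

Step 4
Reactants: 4 silyl ether enal
Product: 5 (2E,5R,6E)-5-[(tert-butyldimethylsilyl)oxy]-8-hydroxy-3,7-dimethylocta-2,6-dienal
Conditions: SeO2 (0.3 equiv), t-BuOOH, CH2Cl2, 0 °C to rt
Reagents that add atoms: tert-butyl hydroperoxide CC(C)(C)OO (oxygen, passed on by catalytic SeO2 O=[Se]=O)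
Why: Riley oxidation (ene reaction, then [2,3]-sigmatropic shift) should attack the electron-rich trisubstituted alkene rather than the enal alkene and oxidize its (E)-methyl group, which leaves the C14 methyl cis to C2.

Step 5
Reactants: 5 allylic alcohol
Product: 6 (2E,4R,6E)-4-[(tert-butyldimethylsilyl)oxy]-2,6-dimethyl-8-oxoocta-2,6-dien-1-yl methyl carbonate
Conditions: ClCO2Me, pyridine, CH2Cl2, 0 °C
Reagents that add atoms: methyl chloroformate COC(Cl)=O
Why: Acylation of the primary allylic alcohol (carbonate formation) installs the leaving group for the later allylic substitution.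

Step 6
Reactants: 7 (S)-4-benzyloxazolidin-2-one; 8 methyl 4-chloro-4-oxobutanoate
Product: 9 methyl 4-[(4S)-4-benzyl-2-oxooxazolidin-3-yl]-4-oxobutanoate
Conditions: n-BuLi, THF, −78 °C; then 8
Reagents that add atoms: none
Why: N-Acylation of the lithiated oxazolidinone with the acid chloride gives the succinate-type imide for the Evans aldol.

Step 7
Reactants: 9 succinate imide; 6 enal carbonate
Product: 11 trans-γ-lactone imide (2R,6R,7S) with the C8 acyl oxazolidinone on C7 and the (E)-C5=C4 chain ending in the C9 methyl carbonate on C6, via syn-aldol adduct 10 (not isolated)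
Conditions: Bu2BOTf, i-Pr2NEt, CH2Cl2, −78 to 0 °C; 6, −78 to 0 °C; pH 7 buffer, MeOH, H2O2; then PPTS (cat.), PhMe, 40 °C
Reagents that add atoms: none
Why: Evans syn-aldol reaction through the Z boron enolate of the imide (Zimmerman–Traxler chair, auxiliary control; the imide and not the ester is enolized) should set C6 as R and C7 syn to it, and mild acid then closes the trans-γ-lactone by attack of the C6 hydroxyl on the methyl ester.

Step 8
Reactants: 11 lactone imide carbonate
Product: 12 α-substituted allyl pinacol boronate (1S,2R,6R,7S): Bpin on C1, isopropenyl group C10(C14)=C9H2, OTBS on C2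
Conditions: Cu(O-t-Bu) (5 mol %), Xantphos (5 mol %), B2pin2, THF, 0 °C to rt
Reagents that add atoms: bis(pinacolato)diboron CC1(C)OB(OC1(C)C)B1OC(C)(C)C(C)(C)O1
Why: Copper-catalysed γ-selective allylic borylation (SN2' substitution of the carbonate by a boryl copper species): allylic 1,3-strain with the C14 methyl holds C2–H in the alkene plane, so boron should add to C1 anti to the bulky silyloxy group and give the (1S) boronate anti to the C2 oxygen; a matched chiral bisphosphine can reinforce this.

Step 9
Reactants: 12 allylboronate imide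
Product: 13 primary alcohol (1S,2R,6R,7R): C8H2OH on C7 of the lactone, allylboronate unchanged
Conditions: NaBH4, THF/H2O, 0 °C
Reagents that add atoms: none
Why: Chemoselective borohydride reduction of the activated N-acyl oxazolidinone (reductive auxiliary cleavage) should spare the γ-lactone and the pinacol boronate at 0 °C.

Step 10
Reactants: 13 boronate alcohol
Product: 15 (1(10)Z,4E,2R,6R,7R,8R)-2-[(tert-butyldimethylsilyl)oxy]-8-hydroxygermacra-1(10),4-dien-12,6-olide, via aldehyde 14 (not isolated)
Conditions: DMP, NaHCO3, CH2Cl2, 0 °C; then PhMe (0.002 M), 60–80 °C; aq. NaHCO3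
Reagents that add atoms: none
Why: Proposed new method: Dess–Martin oxidation unmasks the C8 aldehyde, and at high dilution the C9 terminus of the allylboronate should add to it through a six-membered Zimmerman–Traxler chair (B, C1, C10, C9, C8, O), boron passing to oxygen while the double bond moves to C1=C10; the closest known reaction types are the intermolecular addition of α-substituted 2-methylallyl pinacol boronates to aldehydes, which gives (Z)-trisubstituted homoallylic alcohols with chirality transfer, and the intramolecular allylboration known for five- to seven-membered rings. The ten-membered carbocycle closes by C8–C9 bond formation in an endo mode, the new C1=C10 bond lying inside the ring, which has not been shown for this ring size or for a tether attached at the boron-bearing carbon. The Z geometry should follow because the C2 substituent on C1 takes the axial site, away from 1,2-strain with the C14 methyl and from the pinacol oxygens. The new C8 centre (R) is controlled by the C1 centre (S) of step 8: with C2 axial and the lactone carbon C7 equatorial on the carbonyl carbon, the chair places the oxygen on the required face. The step needs ring closure to outrun intermolecular allylboration and needs a neutral medium, since the aldehyde is a β-acyloxy aldehyde; high dilution, the trans-lactone and the E-C4=C5 alkene that stiffen the tether, and buffered oxidation followed by base-free heating should secure both.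

Step 11
Reactants: 15 macrocyclic hydroxy lactone
Product: 16 (2R,6R,7S,8R)-2-[(tert-butyldimethylsilyl)oxy]-8-[(triethylsilyl)oxy]germacra-1(10)Z,4E-dien-12,6-olide
Conditions: TESOTf, 2,6-lutidine, CH2Cl2, −78 °C
Reagents that add atoms: triethylsilyl triflate CC[Si](CC)(CC)OS(=O)(=O)C(F)(F)F
Why: Silyl ether protection of the hindered C8 hydroxyl prevents alkoxide attack on the lactone (translactonization) under the basic conditions that follow.

Step 12
Reactants: 16 bis-silyl ether lactone
Product: 19 (2R,6R,7S,8R)-2-[(tert-butyldimethylsilyl)oxy]-8-[(triethylsilyl)oxy]germacra-1(10)Z,4E,11(13)-trien-12,6-olide, via Mannich base 17 (not isolated), via ammonium iodide 18 (not isolated)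
Conditions: LiN(i-Pr)2, THF, −78 °C; CH2=NMe2+ I−, −78 to 0 °C; then MeI, THF, rt; aq. NaHCO3
Reagents that add atoms: N,N-dimethylmethyleneiminium iodide C=[N+](C)C.[I-]
Why: Eschenmoser methylenation: Mannich reaction of the lactone lithium enolate with the iminium salt, N-methylation and base-induced elimination of trimethylamine should give the exocyclic C11=C13 alkene.

Step 13
Reactants: 19 α-methylene lactone bis-silyl ether
Product: 20 (2R,6R,7R,8R)-2-[(tert-butyldimethylsilyl)oxy]-8-hydroxygermacra-1(10)Z,4E,11(13)-trien-12,6-olide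
Conditions: PPTS, MeOH/CH2Cl2, 0 °C
Reagents that add atoms: none
Why: Acid-catalysed methanolysis cleaves the triethylsilyl ether far faster than the tert-butyldimethylsilyl ether (selective desilylation), freeing only the C8 hydroxyl.

Step 14
Reactants: 21 methyl (S)-3-hydroxy-2-methylpropanoate
Product: 22 methyl (S)-3-[(tert-butyldimethylsilyl)oxy]-2-methylpropanoate
Conditions: TBSCl, imidazole, CH2Cl2, rt
Reagents that add atoms: tert-butyldimethylsilyl chloride CC(C)(C)[Si](C)(C)Cl
Why: Silyl ether protection of the primary alcohol of the Roche ester, whose stereocentre becomes the side-chain centre of the target.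

Step 15
Reactants: 22 silylated Roche ester
Product: 23 (S)-3-[(tert-butyldimethylsilyl)oxy]-2-methylpropanoic acid
Conditions: LiOH, THF/MeOH/H2O, 0 °C; 1 M HCl
Reagents that add atoms: lithium hydroxide [Li+].[OH-]
Why: Saponification at 0 °C should give the acid without epimerization or β-elimination of the silyloxy group.

Step 16
Reactants: 20 C8 alcohol; 23 side-chain acid
Product: 24 (2R,6R,7R,8R)-2-[(tert-butyldimethylsilyl)oxy]-8-{[(2S)-3-[(tert-butyldimethylsilyl)oxy]-2-methylpropanoyl]oxy}germacra-1(10)Z,4E,11(13)-trien-12,6-olide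
Conditions: EDC·HCl, DMAP, CH2Cl2, 0 °C to rt
Reagents that add atoms: none
Why: Steglich esterification of the secondary C8 alcohol; carbodiimide activation at 0 °C should avoid ketene formation and keep the α-stereocentre of the acid.

Step 17
Reactants: 24 bis-silyl ether ester
Product: 25 target, (2R,6R,7R,8R)-2-hydroxy-8-{[(2S)-3-hydroxy-2-methylpropanoyl]oxy}germacra-1(10)Z,4E,11(13)-trien-12,6-olide
Conditions: HF·pyridine, pyridine, THF, 0 °C to rt
Reagents that add atoms: none
Why: Fluoride-mediated global desilylation under buffered conditions should remove both silyl ethers without acyl migration or conjugate addition to the α-methylene lactone.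

Compound list
1 | 3-methylbut-2-enal | CC(C)=CC=O | starting material
2 | (E)-tert-butyl(dimethyl)[(3-methylbuta-1,3-dien-1-yl)oxy]silane | C=C(C)/C=C/O[Si](C)(C)C(C)(C)C | intermediate
3 | (2E,5R)-5-hydroxy-3,7-dimethylocta-2,6-dienal | O=C/C=C(\C)C[C@@H](O)C=C(C)C | intermediate
4 | (2E,5R)-5-[(tert-butyldimethylsilyl)oxy]-3,7-dimethylocta-2,6-dienal | O=C/C=C(\C)C[C@@H](O[Si](C)(C)C(C)(C)C)C=C(C)C | intermediate
5 | (2E,5R,6E)-5-[(tert-butyldimethylsilyl)oxy]-8-hydroxy-3,7-dimethylocta-2,6-dienal | O=C/C=C(\C)C[C@@H](O[Si](C)(C)C(C)(C)C)/C=C(\C)CO | intermediate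
6 | (2E,4R,6E)-4-[(tert-butyldimethylsilyl)oxy]-2,6-dimethyl-8-oxoocta-2,6-dien-1-yl methyl carbonate | O=C/C=C(\C)C[C@@H](O[Si](C)(C)C(C)(C)C)/C=C(\C)COC(=O)OC | intermediate
7 | (S)-4-benzyloxazolidin-2-one | O=C1N[C@@H](Cc2ccccc2)CO1 | starting material
8 | methyl 4-chloro-4-oxobutanoate | COC(=O)CCC(Cl)=O | starting material
9 | methyl 4-[(4S)-4-benzyl-2-oxooxazolidin-3-yl]-4-oxobutanoate | COC(=O)CCC(=O)N1[C@@H](Cc2ccccc2)COC1=O | intermediate
10 | syn-aldol adduct (2R,6R,7S): C6 hydroxyl, C7 bearing the imide carbonyl C8 and CH2CO2Me | COC(=O)C[C@H](C(=O)N1[C@@H](Cc2ccccc2)COC1=O)[C@H](O)/C=C(\C)C[C@@H](O[Si](C)(C)C(C)(C)C)/C=C(\C)COC(=O)OC | intermediate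
11 | trans-γ-lactone imide (2R,6R,7S) with C9 methyl carbonate | O=C1C[C@H](C(=O)N2[C@@H](Cc3ccccc3)COC2=O)[C@@H](/C=C(\C)C[C@@H](O[Si](C)(C)C(C)(C)C)/C=C(\C)COC(=O)OC)O1 | intermediate
12 | allyl pinacol boronate imide (1S,2R,6R,7S) | O=C1C[C@H](C(=O)N2[C@@H](Cc3ccccc3)COC2=O)[C@@H](/C=C(\C)C[C@@H](O[Si](C)(C)C(C)(C)C)[C@@H](B4OC(C)(C)C(C)(C)O4)C(C)=C)O1 | intermediate
13 | boronate primary alcohol (1S,2R,6R,7R) | O=C1C[C@H](CO)[C@@H](/C=C(\C)C[C@@H](O[Si](C)(C)C(C)(C)C)[C@@H](B2OC(C)(C)C(C)(C)O2)C(C)=C)O1 | intermediate
14 | boronate aldehyde (1S,2R,6R,7S) | O=C1C[C@H](C=O)[C@@H](/C=C(\C)C[C@@H](O[Si](C)(C)C(C)(C)C)[C@@H](B2OC(C)(C)C(C)(C)O2)C(C)=C)O1 | intermediate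
15 | (1(10)Z,4E,2R,6R,7R,8R)-2-[(tert-butyldimethylsilyl)oxy]-8-hydroxygermacra-1(10),4-dien-12,6-olide | C1C(=O)O[C@@H]2/C=C(\C)C[C@@H](O[Si](C)(C)C(C)(C)C)/C=C(/C)C[C@@H](O)[C@@H]12 | intermediate
16 | 8-O-triethylsilyl ether of 15 (2R,6R,7S,8R) | C1C(=O)O[C@@H]2/C=C(\C)C[C@@H](O[Si](C)(C)C(C)(C)C)/C=C(/C)C[C@@H](O[Si](CC)(CC)CC)[C@@H]12 | intermediate
17 | Mannich base, 11-(dimethylaminomethyl) lactone (C11 configuration not defined) | CN(C)CC1C(=O)O[C@@H]2/C=C(\C)C[C@@H](O[Si](C)(C)C(C)(C)C)/C=C(/C)C[C@@H](O[Si](CC)(CC)CC)[C@@H]12 | intermediate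
18 | trimethylammonium iodide of 17 | C[N+](C)(C)CC1C(=O)O[C@@H]2/C=C(\C)C[C@@H](O[Si](C)(C)C(C)(C)C)/C=C(/C)C[C@@H](O[Si](CC)(CC)CC)[C@@H]12.[I-] | intermediate
19 | α-methylene lactone bis-silyl ether (2R,6R,7S,8R) | C=C1C(=O)O[C@@H]2/C=C(\C)C[C@@H](O[Si](C)(C)C(C)(C)C)/C=C(/C)C[C@@H](O[Si](CC)(CC)CC)[C@@H]12 | intermediate
20 | 8-hydroxy α-methylene lactone, 2-O-TBS (2R,6R,7R,8R) | C=C1C(=O)O[C@@H]2/C=C(\C)C[C@@H](O[Si](C)(C)C(C)(C)C)/C=C(/C)C[C@@H](O)[C@@H]12 | intermediate
21 | methyl (S)-3-hydroxy-2-methylpropanoate | C[C@@H](CO)C(=O)OC | starting material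
22 | methyl (S)-3-[(tert-butyldimethylsilyl)oxy]-2-methylpropanoate | C[C@@H](CO[Si](C)(C)C(C)(C)C)C(=O)OC | intermediate
23 | (S)-3-[(tert-butyldimethylsilyl)oxy]-2-methylpropanoic acid | C[C@@H](CO[Si](C)(C)C(C)(C)C)C(=O)O | intermediate
24 | bis-TBS ether of the target (2R,6R,7R,8R,2'S) | C=C1C(=O)O[C@@H]2/C=C(\C)C[C@@H](O[Si](C)(C)C(C)(C)C)/C=C(/C)C[C@@H](OC(=O)[C@@H](C)CO[Si](C)(C)C(C)(C)C)[C@@H]12 | intermediate
25 | CNP0254953.1, (2R,6R,7R,8R)-2-hydroxy-8-{[(2S)-3-hydroxy-2-methylpropanoyl]oxy}germacra-1(10)Z,4E,11(13)-trien-12,6-olide | C=C1C(=O)O[C@@H]2/C=C(\C)C[C@@H](O)/C=C(/C)C[C@@H](OC(=O)[C@@H](C)CO)[C@@H]12 | target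

Total steps: 17. Longest linear sequence: 14 steps (steps 1–5, 7–13, 16 and 17).

Steps most likely to fail

Step 10 (key step, proposed new method). Intermolecular allylboration may outrun ring closure and give oligomers. Ring strain may override the axial and equatorial preferences of the chair and give the E alkene or the C8 epimer. Slow closure may leave time for β-elimination of the lactone carboxylate from the aldehyde. The fallback uses known chemistry, a ring-closing metathesis, which in ten-membered rings favours the Z alkene. It sets out from 2, which is joined to acrolein in the same vinylogous Mukaiyama aldol to give (2E,5R)-5-hydroxy-3-methylhepta-2,6-dienal F1; silylation (TBSCl, imidazole) gives the silyl ether F2. Evans aldol with 9 gives the syn-aldol adduct F3, which lactonizes to the lactone imide F4. NaBH4 gives the primary alcohol F5 and Dess–Martin oxidation the aldehyde F6. Brown methallylboration with the enantiomer of Ipc2B–CH2C(CH3)=CH2 matched for 8R gives the homoallylic alcohol F7. Ring-closing metathesis of the C2 vinyl group and the methallyl group (second-generation Grubbs catalyst, (H2IMes)(PCy3)Cl2Ru=CHPh, PhMe, high dilution) closes C1=C10 with loss of ethene and comes back to the route at 15. Step 8 carries a comparable risk (poor facial selectivity or low reactivity in the borylation) but has no remedy of its own; because this detour needs no boronate, it answers a failure of step 8 as well.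

Step 9. The hydroxy lactone may translactonize under the basic borohydride conditions, with the new C8 alkoxide opening the lactone, or the lactone may be over-reduced. The fallback avoids a free C8 alcohol. It sets out from 12: LiSEt (EtSH, n-BuLi, THF, 0 °C) displaces the auxiliary and gives the S-ethyl thioester F8. Fukuyama reduction (Et3SiH, Pd/C, acetone, rt) then gives the aldehyde directly and comes back to the route at 14, which is diluted and cyclized as in step 10.

Step 2. Facial discrimination on the enal may be poor, and α-attack or conjugate addition may compete with γ-attack. The fallback sets the centre by reagent control and builds the enal afterwards. It sets out from 1: Brown methallylboration with the enantiomer of Ipc2B–CH2C(CH3)=CH2 that gives the R alcohol yields (R)-2,6-dimethylhepta-1,5-dien-4-ol F9, which is silylated (TBSCl, imidazole) to the silyl ether F10. Cross-metathesis of its 1,1-disubstituted alkene with crotonaldehyde (second-generation Hoveyda–Grubbs catalyst, (H2IMes)Cl2Ru=CH(C6H4-2-O-i-Pr), CH2Cl2, 40 °C) gives the (E)-enal and comes back to the route at 4.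

Further compounds
F1 | step 10 | (2E,5R)-5-hydroxy-3-methylhepta-2,6-dienal | O=C/C=C(\C)C[C@@H](O)C=C
F2 | step 10 | (2E,5R)-5-[(tert-butyldimethylsilyl)oxy]-3-methylhepta-2,6-dienal | O=C/C=C(\C)C[C@@H](O[Si](C)(C)C(C)(C)C)C=C
F3 | step 10 | syn-aldol adduct of F2 and 9 | COC(=O)C[C@H](C(=O)N1[C@@H](Cc2ccccc2)COC1=O)[C@H](O)/C=C(\C)C[C@@H](O[Si](C)(C)C(C)(C)C)C=C
F4 | step 10 | trans-γ-lactone imide with C2 vinyl group | O=C1C[C@H](C(=O)N2[C@@H](Cc3ccccc3)COC2=O)[C@@H](/C=C(\C)C[C@@H](O[Si](C)(C)C(C)(C)C)C=C)O1
F5 | step 10 | lactone primary alcohol with C2 vinyl group | O=C1C[C@H](CO)[C@@H](/C=C(\C)C[C@@H](O[Si](C)(C)C(C)(C)C)C=C)O1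
F6 | step 10 | lactone aldehyde with C2 vinyl group | O=C1C[C@H](C=O)[C@@H](/C=C(\C)C[C@@H](O[Si](C)(C)C(C)(C)C)C=C)O1
F7 | step 10 | (8R)-homoallylic alcohol with methallyl and vinyl groups | O=C1C[C@H]([C@H](O)CC(C)=C)[C@@H](/C=C(\C)C[C@@H](O[Si](C)(C)C(C)(C)C)C=C)O1
F8 | step 9 | S-ethyl thioester of the boronate lactone | O=C1C[C@H](C(=O)SCC)[C@@H](/C=C(\C)C[C@@H](O[Si](C)(C)C(C)(C)C)[C@@H](B2OC(C)(C)C(C)(C)O2)C(C)=C)O1
F9 | step 2 | (R)-2,6-dimethylhepta-1,5-dien-4-ol | C=C(C)C[C@@H](O)C=C(C)C
F10 | step 2 | (R)-tert-butyl[(2,6-dimethylhepta-1,5-dien-4-yl)oxy]dimethylsilane | C=C(C)C[C@@H](O[Si](C)(C)C(C)(C)C)C=C(C)C
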